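**Plan**

- Retrosynthesis: the O4'–Si bond is cut first, then both CH2–CH bonds of the prenyl groups. C6 and C8 of ring A each lie ortho to a free phenol (O5–H/O7–H) and carry CH2–CH=C(CH3)2, so each prenyl group divides into a phenolic CH2NMe2 arm and a 2-methylprop-1-enylboron nucleophile.
- Next the two C(aryl)–CH2N bonds are cut (double Mannich reaction). The pyranone ring C is cut at O1–C2 and C2–C3 (one carbon from an amide acetal) and at C4–C4a (aryllithium plus arylacetaldehyde). The pyran fused to ring B is cut at its O–C(CH3)2 and aryl–CH= bonds (propargyl ether Claisen cascade).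
- Forward: pyran on ring B (steps 1–3), homologation to the arylacetaldehyde (4–5), union with lithiated tris-MOM phloroglucinol and oxidation (6–8), closure of ring C (9–10), double aminomethylation (11), double prenyl assembly (12), desilylation (13).
- Stereochemistry: the target is achiral. The enol ether geometry in 6 and the carbinol centre in 11 are each erased one step later.

Key step: step 12

Assumption: in steps 11 and 12 the C8 position is taken to react before C6 (the reverse order gives the same products); enol ether 6 is an E/Z mixture and carbinol 11 a racemate. Steps 11 and 12 each incorporate two equivalents of their second reactant (15 and 18), so the second equivalent is also entered on the line for reagents that add atoms.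

**Route**

Step 1
Reactants: 1 2,4-dihydroxybenzaldehyde
Product: 2 2-hydroxy-4-(triisopropylsilyloxy)benzaldehyde
Conditions: TIPSCl (1.05 equiv), imidazole, CH2Cl2, 0 °C to rt
Reagents that add atoms: triisopropylsilyl chloride (TIPSCl), CC(C)[Si](Cl)(C(C)C)C(C)C
Why: Selective phenol silylation: the 2-OH is tied up in a hydrogen bond to the neighbouring formyl oxygen, so the bulky silyl chloride should react only at the free and more acidic 4-OH.

Step 2
Reactants: 2 2-hydroxy-4-(triisopropylsilyloxy)benzaldehyde; 3 3-chloro-3-methylbut-1-yne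
Product: 4 2-[(2-methylbut-3-yn-2-yl)oxy]-4-(triisopropylsilyloxy)benzaldehyde
Conditions: CuCl2 (1 mol %), DBU, dry MeCN, 0 °C
Reagents that add atoms: none
Why: Copper-catalysed O-propargylation of a phenol with a tertiary propargylic chloride (via a copper acetylide-derived electrophile) is established for hydrogen-bonded salicylaldehyde phenols, and the amine base in dry MeCN at 0 °C should leave the hindered aryl silyl ether untouched.

Step 3
Reactants: 4 2-[(2-methylbut-3-yn-2-yl)oxy]-4-(triisopropylsilyloxy)benzaldehyde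
Product: 5 2,2-dimethyl-5-(triisopropylsilyloxy)-2H-chromene-8-carbaldehyde
Conditions: N,N-diethylaniline, 180 °C
Reagents that add atoms: none
Why: Thermal aryl propargyl ether Claisen rearrangement can only reach C3 because C1 carries the formyl group, and the resulting ortho-allenyl phenol closes to the 2,2-dimethyl-2H-chromene by 1,5-hydrogen shift and oxa-6π electrocyclisation, which places the pyran oxygen next to the carbon that will bear ring C.

Step 4
Reactants: 5 2,2-dimethyl-5-(triisopropylsilyloxy)-2H-chromene-8-carbaldehyde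
Product: 6 8-(2-methoxyethenyl)-2,2-dimethyl-5-(triisopropylsilyloxy)-2H-chromene (E/Z mixture)
Conditions: Ph3P(CH2OMe)Cl, NaN(SiMe3)2, THF, 0 °C to rt
Reagents that add atoms: (methoxymethyl)triphenylphosphonium chloride, COC[P+](c1ccccc1)(c1ccccc1)c1ccccc1.[Cl-]
Why: Wittig olefination with methoxymethylidenetriphenylphosphorane is the standard one-carbon homologation of an aromatic aldehyde, and the enol ether geometry is irrelevant because both isomers hydrolyse to the same aldehyde.

Step 5
Reactants: 6 8-(2-methoxyethenyl)-2,2-dimethyl-5-(triisopropylsilyloxy)-2H-chromene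
Product: 7 2-[2,2-dimethyl-5-(triisopropylsilyloxy)-2H-chromen-8-yl]acetaldehyde
Conditions: 2 M aq. HCl, THF, 40 °C; crude aldehyde used at once
Reagents that add atoms: water, O
Why: Acid-catalysed enol ether hydrolysis (C-protonation, hemiacetal, loss of methanol) releases the arylacetaldehyde under conditions in which an aryl triisopropylsilyl ether and a 2,2-dimethylchromene are stable.

Step 6
Reactants: 8 phloroglucinol
Product: 9 1,3,5-tris(methoxymethoxy)benzene
Conditions: NaH (3.6 equiv), MOMCl (3.6 equiv), DMF, 0 °C to rt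
Reagents that add atoms: chloromethyl methyl ether (MOMCl, three equivalents incorporated), COCCl
Why: Williamson O-alkylation of the phloroglucinol trianion with chloromethyl methyl ether gives the known tris-MOM ether, whose acetal oxygens direct the lithiation of step 7.

Step 7
Reactants: 9 1,3,5-tris(methoxymethoxy)benzene; 7 2-[2,2-dimethyl-5-(triisopropylsilyloxy)-2H-chromen-8-yl]acetaldehyde
Product: 11 2-[2,2-dimethyl-5-(triisopropylsilyloxy)-2H-chromen-8-yl]-1-[2,4,6-tris(methoxymethoxy)phenyl]ethan-1-ol (racemate), via 2,4,6-tris(methoxymethoxy)phenyllithium 10 (not isolated)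
Conditions: 9 (1.3 equiv), n-BuLi, THF, 0 °C to rt; then 7, −78 °C; aq. NH4Cl
Reagents that add atoms: none
Why: Directed ortho-lithiation between two OMOM groups gives a chelated aryllithium whose 1,2-addition to the aldehyde at −78 °C should outrun enolisation; the carbinol centre is formed as a racemate and is erased by the oxidation in step 8.

Step 8
Reactants: 11 2-[2,2-dimethyl-5-(triisopropylsilyloxy)-2H-chromen-8-yl]-1-[2,4,6-tris(methoxymethoxy)phenyl]ethan-1-ol
Product: 12 2-[2,2-dimethyl-5-(triisopropylsilyloxy)-2H-chromen-8-yl]-1-[2,4,6-tris(methoxymethoxy)phenyl]ethan-1-one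
Conditions: Dess–Martin periodinane, CH2Cl2, 0 °C to rt
Reagents that add atoms: none
Why: Dess–Martin oxidation of a secondary benzylic alcohol proceeds under near-neutral conditions that should spare the MOM acetals, the silyl ether, the chromene alkene and the acidic benzylic CH2 of the product.

Step 9
Reactants: 12 2-[2,2-dimethyl-5-(triisopropylsilyloxy)-2H-chromen-8-yl]-1-[2,4,6-tris(methoxymethoxy)phenyl]ethan-1-one
Product: 13 3-(dimethylamino)-2-[2,2-dimethyl-5-(triisopropylsilyloxy)-2H-chromen-8-yl]-1-[2,4,6-tris(methoxymethoxy)phenyl]prop-2-en-1-one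
Conditions: Me2NCH(OMe)2, toluene, 100 °C
Reagents that add atoms: N,N-dimethylformamide dimethyl acetal, COC(OC)N(C)C
Why: Condensation of the doubly activated CH2 (benzylic and alpha to the ketone) with the amide acetal gives the enaminone and installs the carbon that becomes C2, while the fully protected ring A is shielded from O-methylation by the reagent.

Step 10
Reactants: 13 3-(dimethylamino)-2-[2,2-dimethyl-5-(triisopropylsilyloxy)-2H-chromen-8-yl]-1-[2,4,6-tris(methoxymethoxy)phenyl]prop-2-en-1-one
Product: 14 5,7-dihydroxy-3-[2,2-dimethyl-5-(triisopropylsilyloxy)-2H-chromen-8-yl]-4H-chromen-4-one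
Conditions: HCl (1 M in MeOH/THF), 40 °C, stopped when the 7-O-MOM group is gone
Reagents that add atoms: none
Why: Acidic methanolysis of the MOM acetals frees the ortho phenol, which adds to the protonated enaminone and expels dimethylamine (6-endo-trig oxa-Michael addition–elimination, a standard isoflavone ring closure), and aryl triisopropylsilyl ethers are cleaved much more slowly than MOM acetals under these conditions.

Step 11
Reactants: 14 5,7-dihydroxy-3-[2,2-dimethyl-5-(triisopropylsilyloxy)-2H-chromen-8-yl]-4H-chromen-4-one; 15 bis(dimethylamino)methane (two equivalents incorporated)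
Product: 17 6,8-bis[(dimethylamino)methyl]-5,7-dihydroxy-3-[2,2-dimethyl-5-(triisopropylsilyloxy)-2H-chromen-8-yl]-4H-chromen-4-one, via 8-aminomethyl isoflavone 16 (not isolated)
Conditions: CH2(NMe2)2 (4 equiv), 1,4-dioxane, 90 °C
Reagents that add atoms: bis(dimethylamino)methane (compound 15, second equivalent), CN(C)CN(C)C
Why: Phenol Mannich aminomethylation with the aminal as iminium source takes place ortho to free phenols only, so one equivalent of the aminal delivers CH2NMe2 to C8 and a second to C6 of ring A (each releasing dimethylamine), as known for 5,7-dihydroxyisoflavones, while the silylated ring B has no free hydroxyl to direct the reaction.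

Step 12
Reactants: 17 6,8-bis[(dimethylamino)methyl]-5,7-dihydroxy-3-[2,2-dimethyl-5-(triisopropylsilyloxy)-2H-chromen-8-yl]-4H-chromen-4-one; 18 2-methylprop-1-enylboronic acid (two equivalents incorporated)
Product: 22 4'-O-triisopropylsilyl Kanzonol L, via C8 ortho-quinone methide 19 (not isolated), via 8-prenyl 6-aminomethyl isoflavone 20 (not isolated), via C6 ortho-quinone methide 21 (not isolated)
Conditions: Me2C=CHB(OH)2 (5 equiv), toluene (0.02 M), 4 Å molecular sieves, 100 °C; aqueous work-up
Reagents that add atoms: 2-methylprop-1-enylboronic acid (compound 18, second equivalent), CC(C)=CB(O)O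
Why: The boronic acid esterifies the phenol oxygen next to each benzylic amine while dimethylamine departs, unveiling an ortho-quinone methide (exocyclic CH2 at C8 first, then at C6) whose oxygen carries a tetracoordinate alkenylboronate; the 2-methylpropenyl group then migrates from boron to the methide carbon through a six-membered transition state, re-aromatising ring A and forming the CH2–CH bond of each prenyl group, one boronic acid being consumed per arm. The closest known reaction type is the 1,4-addition of alkenylboronic acids and boronates to ortho-quinone methides generated in situ from ortho-hydroxybenzyl precursors, a relative of the Petasis borono-Mannich alkenyl transfer. No ring is closed and no stereocenter is formed, and the trisubstituted alkene is carried over unchanged from the reagent. The selectivity needed is 1,4-alkenyl transfer in preference to hetero-Diels–Alder capture of the quinone methide by the chromene or the first prenyl alkene and to quinone methide dimerisation; intramolecular delivery from boron held on the quinone methide oxygen, high dilution and excess boronic acid should secure it. Regiochemistry is not at stake, because the carbon electrophiles were fixed at C6 and C8 in step 11 and O4' is silylated.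

Step 13
Reactants: 22 4'-O-triisopropylsilyl Kanzonol L
Product: 23 Kanzonol L
Conditions: Bu4NF, AcOH, THF, 0 °C
Reagents that add atoms: none
Why: Fluoride-induced cleavage of the aryl silyl ether with acetic acid buffering should free O4'–H without touching the prenyl and chromene alkenes or promoting base-mediated cyclisation of the ortho-prenyl phenols.

**Compound list**

1 | 2,4-dihydroxybenzaldehyde | O=Cc1ccc(O)cc1O | starting material
2 | 2-hydroxy-4-(triisopropylsilyloxy)benzaldehyde | O=Cc1ccc(O[Si](C(C)C)(C(C)C)C(C)C)cc1O | intermediate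
3 | 3-chloro-3-methylbut-1-yne | CC(C)(Cl)C#C | starting material
4 | 2-[(2-methylbut-3-yn-2-yl)oxy]-4-(triisopropylsilyloxy)benzaldehyde | O=Cc1ccc(O[Si](C(C)C)(C(C)C)C(C)C)cc1OC(C)(C)C#C | intermediate
5 | 2,2-dimethyl-5-(triisopropylsilyloxy)-2H-chromene-8-carbaldehyde | O=Cc1ccc(O[Si](C(C)C)(C(C)C)C(C)C)c2c1OC(C)(C)C=C2 | intermediate
6 | 8-(2-methoxyethenyl)-2,2-dimethyl-5-(triisopropylsilyloxy)-2H-chromene (E/Z mixture) | COC=Cc1ccc(O[Si](C(C)C)(C(C)C)C(C)C)c2c1OC(C)(C)C=C2 | intermediate
7 | 2-[2,2-dimethyl-5-(triisopropylsilyloxy)-2H-chromen-8-yl]acetaldehyde | O=CCc1ccc(O[Si](C(C)C)(C(C)C)C(C)C)c2c1OC(C)(C)C=C2 | intermediate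
8 | phloroglucinol | Oc1cc(O)cc(O)c1 | starting material
9 | 1,3,5-tris(methoxymethoxy)benzene | COCOc1cc(OCOC)cc(OCOC)c1 | intermediate
10 | 2,4,6-tris(methoxymethoxy)phenyllithium (not isolated) | [Li]c1c(OCOC)cc(OCOC)cc1OCOC | intermediate
11 | 2-[2,2-dimethyl-5-(triisopropylsilyloxy)-2H-chromen-8-yl]-1-[2,4,6-tris(methoxymethoxy)phenyl]ethan-1-ol (racemate) | COCOc1cc(OCOC)c(C(O)Cc2ccc(O[Si](C(C)C)(C(C)C)C(C)C)c3c2OC(C)(C)C=C3)c(OCOC)c1 | intermediate
12 | 2-[2,2-dimethyl-5-(triisopropylsilyloxy)-2H-chromen-8-yl]-1-[2,4,6-tris(methoxymethoxy)phenyl]ethan-1-one | COCOc1cc(OCOC)c(C(=O)Cc2ccc(O[Si](C(C)C)(C(C)C)C(C)C)c3c2OC(C)(C)C=C3)c(OCOC)c1 | intermediate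
13 | 3-(dimethylamino)-2-[2,2-dimethyl-5-(triisopropylsilyloxy)-2H-chromen-8-yl]-1-[2,4,6-tris(methoxymethoxy)phenyl]prop-2-en-1-one | CN(C)C=C(C(=O)c1c(OCOC)cc(OCOC)cc1OCOC)c1ccc(O[Si](C(C)C)(C(C)C)C(C)C)c2c1OC(C)(C)C=C2 | intermediate
14 | 5,7-dihydroxy-3-[2,2-dimethyl-5-(triisopropylsilyloxy)-2H-chromen-8-yl]-4H-chromen-4-one | O=c1c(-c2ccc(O[Si](C(C)C)(C(C)C)C(C)C)c3c2OC(C)(C)C=C3)coc2cc(O)cc(O)c12 | intermediate
15 | bis(dimethylamino)methane | CN(C)CN(C)C | starting material
16 | 8-[(dimethylamino)methyl]-5,7-dihydroxy-3-[2,2-dimethyl-5-(triisopropylsilyloxy)-2H-chromen-8-yl]-4H-chromen-4-one (not isolated) | CN(C)Cc1c(O)cc(O)c2c(=O)c(-c3ccc(O[Si](C(C)C)(C(C)C)C(C)C)c4c3OC(C)(C)C=C4)coc12 | intermediate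
17 | 6,8-bis[(dimethylamino)methyl]-5,7-dihydroxy-3-[2,2-dimethyl-5-(triisopropylsilyloxy)-2H-chromen-8-yl]-4H-chromen-4-one | CN(C)Cc1c(O)c(CN(C)C)c2occ(-c3ccc(O[Si](C(C)C)(C(C)C)C(C)C)c4c3OC(C)(C)C=C4)c(=O)c2c1O | intermediate
18 | 2-methylprop-1-enylboronic acid | CC(C)=CB(O)O | starting material
19 | 6-[(dimethylamino)methyl]-5-hydroxy-8-methylidene-3-[2,2-dimethyl-5-(triisopropylsilyloxy)-2H-chromen-8-yl]-8H-chromene-4,7-dione, the C8 ortho-quinone methide (not isolated) | C=C1C(=O)C(CN(C)C)=C(O)C2=C1OC=C(c3ccc(O[Si](C(C)C)(C(C)C)C(C)C)c4c3OC(C)(C)C=C4)C2=O | intermediate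
20 | 6-[(dimethylamino)methyl]-5,7-dihydroxy-8-(3-methylbut-2-en-1-yl)-3-[2,2-dimethyl-5-(triisopropylsilyloxy)-2H-chromen-8-yl]-4H-chromen-4-one (not isolated) | CN(C)Cc1c(O)c(CC=C(C)C)c2occ(-c3ccc(O[Si](C(C)C)(C(C)C)C(C)C)c4c3OC(C)(C)C=C4)c(=O)c2c1O | intermediate
21 | 5-hydroxy-6-methylidene-8-(3-methylbut-2-en-1-yl)-3-[2,2-dimethyl-5-(triisopropylsilyloxy)-2H-chromen-8-yl]-6H-chromene-4,7-dione, the C6 ortho-quinone methide (not isolated) | C=C1C(=O)C(CC=C(C)C)=C2OC=C(c3ccc(O[Si](C(C)C)(C(C)C)C(C)C)c4c3OC(C)(C)C=C4)C(=O)C2=C1O | intermediate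
22 | 4'-O-triisopropylsilyl Kanzonol L: 5,7-dihydroxy-6,8-bis(3-methylbut-2-en-1-yl)-3-[2,2-dimethyl-5-(triisopropylsilyloxy)-2H-chromen-8-yl]-4H-chromen-4-one | CC(C)=CCc1c(O)c(CC=C(C)C)c2occ(-c3ccc(O[Si](C(C)C)(C(C)C)C(C)C)c4c3OC(C)(C)C=C4)c(=O)c2c1O | intermediate
23 | Kanzonol L: 5,7-dihydroxy-3-(5-hydroxy-2,2-dimethyl-2H-chromen-8-yl)-6,8-bis(3-methylbut-2-en-1-yl)-4H-chromen-4-one | CC(C)=CCc1c(O)c(CC=C(C)C)c2occ(-c3ccc(O)c4c3OC(C)(C)C=C4)c(=O)c2c1O | target

**Step count and risks**

Total step count: 13. Longest linear sequence: 12 steps (steps 1–5, then 7–13); step 6 is a one-step side branch.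

Steps most likely to fail:

Step 12. Ionisation to the quinone methide may lag behind protodeboronation of the reagent, or the quinone methide may be consumed by hetero-Diels–Alder capture (chromene or first prenyl alkene) or dimerisation, leaving the second arm incompletely converted. The fallback sets out from 17: exhaustive N-methylation with MeI in acetone would give the 6,8-bis[(trimethylammonio)methyl] diiodide F1, whose quinone methides form on deprotonation at low temperature. Treatment with excess 2-methylprop-1-enylmagnesium bromide (THF, −78 °C to 0 °C) would then deprotonate the phenols and add 1,4 to each quinone methide as it forms, coming back to the route at 22.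

Step 10. Cleavage of the aryl silyl ether may compete with removal of the slowest (7-O) MOM group, or MOM removal may stop short. The fallback sets out from 13: the acid treatment would be driven to completion (3 M HCl, MeOH, 60 °C) to give the fully deprotected triol 5,7-dihydroxy-3-(5-hydroxy-2,2-dimethyl-2H-chromen-8-yl)-4H-chromen-4-one F2. Silylation with TIPSCl and imidazole in DMF (the chelated 5-OH stays free) would give the 7,4'-bis-silyl ether F3. K2CO3 in MeOH at 0 °C would then remove only the 7-O-silyl group, whose phenoxide is a vinylogous carboxylate and a far better leaving group, coming back to the route at 14.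

Step 7. The aryllithium may deprotonate the enolisable, aldol-prone arylacetaldehyde instead of adding to it. The fallback sets out from 7: Pinnick oxidation (NaClO2, NaH2PO4, 2-methylbut-2-ene, t-BuOH/H2O) would give 2-[2,2-dimethyl-5-(triisopropylsilyloxy)-2H-chromen-8-yl]acetic acid F4. Coupling with MeNHOMe·HCl (EDC·HCl, i-Pr2NEt, CH2Cl2) would give the Weinreb amide F5, and acylation of aryllithium 10 with F5 at −78 °C would give the ketone directly, coming back to the route at 12 and bypassing 11 and step 8.

**Further compounds**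

F1 | step 12 | 6,8-bis[(trimethylammonio)methyl]-5,7-dihydroxy-3-[2,2-dimethyl-5-(triisopropylsilyloxy)-2H-chromen-8-yl]-4H-chromen-4-one diiodide | C[N+](C)(C)Cc1c(O)c(C[N+](C)(C)C)c2occ(-c3ccc(O[Si](C(C)C)(C(C)C)C(C)C)c4c3OC(C)(C)C=C4)c(=O)c2c1O.[I-].[I-]
F2 | step 10 | 5,7-dihydroxy-3-(5-hydroxy-2,2-dimethyl-2H-chromen-8-yl)-4H-chromen-4-one | O=c1c(-c2ccc(O)c3c2OC(C)(C)C=C3)coc2cc(O)cc(O)c12
F3 | step 10 | 5-hydroxy-7-(triisopropylsilyloxy)-3-[2,2-dimethyl-5-(triisopropylsilyloxy)-2H-chromen-8-yl]-4H-chromen-4-one | O=c1c(-c2ccc(O[Si](C(C)C)(C(C)C)C(C)C)c3c2OC(C)(C)C=C3)coc2cc(O[Si](C(C)C)(C(C)C)C(C)C)cc(O)c12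
F4 | step 7 | 2-[2,2-dimethyl-5-(triisopropylsilyloxy)-2H-chromen-8-yl]acetic acid | OC(=O)Cc1ccc(O[Si](C(C)C)(C(C)C)C(C)C)c2c1OC(C)(C)C=C2
F5 | step 7 | N-methoxy-N-methyl-2-[2,2-dimethyl-5-(triisopropylsilyloxy)-2H-chromen-8-yl]acetamide | CON(C)C(=O)Cc1ccc(O[Si](C(C)C)(C(C)C)C(C)C)c2c1OC(C)(C)C=C2
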